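**Retrosynthetic overview**
1. Target 14 ⇒ acid 13 by disconnecting the lactone C3–O bond; it is closed last by an enantioselective benzylic C–H lactonisation, which sets C3 (S).
2. 13 ⇒ epoxy acid 7 + acetone N,N-dimethylhydrazone 8: azaenolate opening at the epoxide CH2, O-acetylation, hydrazone hydrolysis; the side-chain (R) centre comes unchanged from the epoxide.
3. 7 ⇒ 2,4-dimethoxy-6-methylbenzoic acid 4 + bromo-epoxide 3 by lateral (benzylic) alkylation.
4. 3 ⇒ 11-bromoundec-1-ene 1 by epoxidation and hydrolytic kinetic resolution.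
5. Ring order: oxirane (step 1, opened in step 4), then the phthalide lactone (step 5); the benzene ring is bought.

Assumption: compounds 1, 4 and 8 are bought as such.
Assumption: the bisoxazoline is used as the enantiomer that gives (3S) in step 5; the sense is fixed in a model run.

**Step 1**
Reactants: 1 11-bromoundec-1-ene
Product: 2 rac-2-(9-bromononyl)oxirane
Conditions: mCPBA (1.2 equiv), CH2Cl2, 0 °C → rt
Reagents that add atoms: mCPBA, O=C(OO)c1cccc(Cl)c1
Why: Prilezhaev epoxidation of the only alkene; the primary bromide is inert to peracid and the racemate is resolved in the next step.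

**Step 2**
Reactants: 2 rac-2-(9-bromononyl)oxirane
Product: 3 (2R)-2-(9-bromononyl)oxirane
Conditions: (R,R)-(salen)Co(OAc) (0.5 mol%; salen = N,N'-bis(3,5-di-tert-butylsalicylidene)cyclohexane-1,2-diamine dianion, trivalent cobalt), H2O (0.55 equiv), minimal THF, 0 °C → rt, 18 h; chromatography
Reagents that add atoms: none
Why: Jacobsen hydrolytic kinetic resolution; the (R,R)-catalyst hydrates the (S)-epoxide selectively, so the (R)-epoxide (the later acetate centre) is recovered in >99% ee at about 55% conversion, and alkyl bromides are tolerated.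

**Step 3**
Reactants: 4 2,4-dimethoxy-6-methylbenzoic acid; 3 (2R)-2-(9-bromononyl)oxirane
Product: 7 2,4-dimethoxy-6-{10-[(2R)-oxiran-2-yl]decyl}benzoic acid, via benzylic dianion 5 (not isolated), via lithium carboxylate of the epoxy acid 6 (not isolated)
Conditions: lithium diisopropylamide (2.1 equiv), THF, −78 → 0 → −78 °C; 3 (0.95 equiv), −78 → −20 °C; cold 1 M H3PO4 to pH 4, used crude
Reagents that add atoms: none
Why: Lateral lithiation of the o-toluate dianion and SN2 alkylation; the benzylic carbanion displaces primary bromide far faster than it opens an unactivated epoxide without a Lewis acid, and the stereocentre is not touched.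

**Step 4**
Reactants: 7 2,4-dimethoxy-6-{10-[(2R)-oxiran-2-yl]decyl}benzoic acid; 8 acetone N,N-dimethylhydrazone
Product: 13 2-[(11R)-11-acetoxy-14-oxopentadecyl]-4,6-dimethoxybenzoic acid, via sodium carboxylate of the epoxy acid 9 (not isolated), via lithiated hydrazone 10 (not isolated), via lithium alkoxide sodium carboxylate 11 (not isolated), via acetoxy hydrazone sodium carboxylate 12 (not isolated)
Conditions: 7, NaN(SiMe3)2 (1.0 equiv), THF, −78 → 0 °C; cannulated into 8 + n-BuLi (1.5 equiv each, THF, −78 → 0 °C); 0 °C → rt; Ac2O (2 equiv), 0 °C; sat. aq. oxalic acid/Et2O, rt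
Reagents that add atoms: acetic anhydride, CC(=O)OC(C)=O; water, O
Why: The acid is first masked as its THF-soluble sodium carboxylate with the non-nucleophilic silylamide so that no azaenolate is spent on the acidic proton, then a Corey–Enders hydrazone azaenolate opens the terminal epoxide at its CH2 carbon (the C–O bond at the stereocentre is not broken, so R is retained), the lithium alkoxide is acetylated in situ, and mild oxalic acid hydrolysis frees the methyl ketone and the carboxylic acid without cleaving the acetate.

**Step 5**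
Reactants: 13 2-[(11R)-11-acetoxy-14-oxopentadecyl]-4,6-dimethoxybenzoic acid
Product: 14 (3S)-3-[(10R)-10-acetoxy-13-oxotetradecyl]-5,7-dimethoxy-2-benzofuran-1(3H)-one
Conditions: Cu(MeCN)4BF4 (10 mol%), Ph-BOX [2,2'-(propane-2,2-diyl)bis(4-phenyl-4,5-dihydrooxazole), 12 mol%; the enantiomer that furnishes the (3S)-lactone], N-fluoro-2,4,6-trimethylpyridinium tetrafluoroborate (1.3 equiv), Li2CO3 (1.2 equiv), MeCN/PhCF3 1:1, 390 nm LEDs, 0 °C
Reagents that add atoms: none
Why: Proposed new method: a copper-catalysed, light-driven enantioselective dehydrogenative benzylic C–H lactonisation. The N–F oxidant turns monovalent copper into a bisoxazoline-bound divalent copper fluoride, which exchanges with the substrate carboxylate. 390 nm ligand-to-metal charge transfer homolyses the Cu–O bond to an aroyloxyl radical, which takes the neighbouring benzylic hydrogen by 1,5-HAT (six-membered transition state, about 25 kcal/mol downhill) faster than it loses CO2; this confines C–H cleavage to C3 despite the many other CH2 groups. The benzylic radical is captured by a chiral divalent copper centre bound to the same carboxylate, and C–O reductive elimination from the resulting six-membered trivalent copper metallacycle closes the lactone and sets C3 (S) under ligand control. The two methoxy groups are meta to C3, so a free benzylic cation, which would erode ee, is disfavoured. The closest known reaction types are racemic 1,5-HAT dehydrogenative lactonisations of 2-alkylbenzoic acids, Kharasch–Sosnovsky acyloxylation, copper/bisoxazoline radical-relay benzylic C–H cyanation, and copper LMCT activation of aryl carboxylates.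

**Compound list**
1 | 11-bromoundec-1-ene | C=CCCCCCCCCCBr | starting material
2 | rac-2-(9-bromononyl)oxirane | BrCCCCCCCCCC1CO1 | intermediate
3 | (2R)-2-(9-bromononyl)oxirane | BrCCCCCCCCC[C@@H]1CO1 | intermediate
4 | 2,4-dimethoxy-6-methylbenzoic acid | COc1cc(C)c(C(=O)O)c(OC)c1 | starting material
5 | lithium 2-(lithiomethyl)-4,6-dimethoxybenzoate (benzylic dianion, not isolated) | [Li]Cc1cc(OC)cc(OC)c1C(=O)O[Li] | intermediate
6 | lithium 2,4-dimethoxy-6-{10-[(2R)-oxiran-2-yl]decyl}benzoate (not isolated) | COc1cc(OC)c(C(=O)O[Li])c(CCCCCCCCCC[C@@H]2CO2)c1 | intermediate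
7 | 2,4-dimethoxy-6-{10-[(2R)-oxiran-2-yl]decyl}benzoic acid | COc1cc(OC)c(C(=O)O)c(CCCCCCCCCC[C@@H]2CO2)c1 | intermediate
8 | acetone N,N-dimethylhydrazone | CC(C)=NN(C)C | starting material
9 | sodium 2,4-dimethoxy-6-{10-[(2R)-oxiran-2-yl]decyl}benzoate (not isolated) | COc1cc(OC)c(C(=O)O[Na])c(CCCCCCCCCC[C@@H]2CO2)c1 | intermediate
10 | [2-(2,2-dimethylhydrazinylidene)propyl]lithium (not isolated) | [Li]CC(C)=NN(C)C | intermediate
11 | lithium alkoxide sodium carboxylate of 2-[(11R)-14-(2,2-dimethylhydrazinylidene)-11-hydroxypentadecyl]-4,6-dimethoxybenzoic acid (not isolated) | COc1cc(OC)c(C(=O)O[Na])c(CCCCCCCCCC[C@H](CCC(C)=NN(C)C)O[Li])c1 | intermediate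
12 | sodium 2-[(11R)-11-acetoxy-14-(2,2-dimethylhydrazinylidene)pentadecyl]-4,6-dimethoxybenzoate (not isolated) | COc1cc(OC)c(C(=O)O[Na])c(CCCCCCCCCC[C@H](CCC(C)=NN(C)C)OC(C)=O)c1 | intermediate
13 | 2-[(11R)-11-acetoxy-14-oxopentadecyl]-4,6-dimethoxybenzoic acid | COc1cc(OC)c(C(=O)O)c(CCCCCCCCCC[C@H](CCC(C)=O)OC(C)=O)c1 | intermediate
14 | (3S)-3-[(10R)-10-acetoxy-13-oxotetradecyl]-5,7-dimethoxy-2-benzofuran-1(3H)-one | COc1cc(OC)c2c(c1)[C@H](CCCCCCCCC[C@H](CCC(C)=O)OC(C)=O)OC2=O | target

**Step count and risks**
Total steps: 5. Longest linear sequence: 5 (1 → 2 → 3 → 7 → 13 → 14). No protecting groups.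

Steps most likely to fail:

Step 3 (bromide versus epoxide chemoselectivity). The benzylic anion may open the epoxide or alkylate incompletely. The fallback reverses the order of events. It sets out from 4 (as dianion 5) and 1: alkylation with 11-bromoundec-1-ene under the same lithium diisopropylamide conditions gives 2-(dodec-11-en-1-yl)-4,6-dimethoxybenzoic acid F1. Epoxidation with mCPBA in CH2Cl2 gives rac-2,4-dimethoxy-6-[10-(oxiran-2-yl)decyl]benzoic acid F2. Hydrolytic kinetic resolution of F2 with (R,R)-(salen)Co(OAc) and 0.55 equiv H2O leaves the (R)-epoxide; the hindered 2,6-disubstituted carboxyl is a poor nucleophile toward the cobalt-bound epoxide. The fallback comes back to the route at 7.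

Step 4 (one-pot opening, acetylation and hydrolysis). The azaenolate may react sluggishly with the carboxylate-bearing epoxide, or the acetic anhydride quench may be messy. The fallback replaces the azaenolate by an alkene as the masked ketone. It sets out from 7: 2-methylallylmagnesium chloride (2.5 equiv, the first equivalent deprotonates the acid) with CuI (10 mol%) in THF at −30 °C opens the epoxide at CH2 to give 2-[(11R)-11-hydroxy-14-methylpentadec-14-en-1-yl]-4,6-dimethoxybenzoic acid F3. Ac2O/pyridine/DMAP followed by aqueous work-up gives 2-[(11R)-11-acetoxy-14-methylpentadec-14-en-1-yl]-4,6-dimethoxybenzoic acid F4. Lemieux–Johnson cleavage of the 1,1-disubstituted alkene (K2OsO2(OH)4 2 mol%, NaIO4, 2,6-lutidine, dioxane/H2O) gives the methyl ketone. The fallback comes back at 13.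

Step 5 (the proposed new lactonisation). The risks are low enantioselectivity, decarboxylation of the aroyloxyl radical, and fluorination of the electron-rich ring. The fallback uses known chemistry without stereocontrol and then separates. It sets out from 13: the classical peroxydisulfate lactonisation of 2-alkylbenzoic acids (K2S2O8 2 equiv, CuSO4 10 mol%, MeCN/H2O, 60 °C) gives (3RS)-3-[(10R)-10-acetoxy-13-oxotetradecyl]-5,7-dimethoxy-2-benzofuran-1(3H)-one F5 as a 1:1 mixture of C3 epimers. Preparative HPLC on an amylose-based chiral phase removes (3R)-3-[(10R)-10-acetoxy-13-oxotetradecyl]-5,7-dimethoxy-2-benzofuran-1(3H)-one F6. The fallback comes back at 14, with at most half the material.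

**Further compounds**
F1 | step 3 | 2-(dodec-11-en-1-yl)-4,6-dimethoxybenzoic acid | COc1cc(OC)c(C(=O)O)c(CCCCCCCCCCC=C)c1
F2 | step 3 | rac-2,4-dimethoxy-6-[10-(oxiran-2-yl)decyl]benzoic acid | COc1cc(OC)c(C(=O)O)c(CCCCCCCCCCC2CO2)c1
F3 | step 4 | 2-[(11R)-11-hydroxy-14-methylpentadec-14-en-1-yl]-4,6-dimethoxybenzoic acid | COc1cc(OC)c(C(=O)O)c(CCCCCCCCCC[C@H](CCC(C)=C)O)c1
F4 | step 4 | 2-[(11R)-11-acetoxy-14-methylpentadec-14-en-1-yl]-4,6-dimethoxybenzoic acid | COc1cc(OC)c(C(=O)O)c(CCCCCCCCCC[C@H](CCC(C)=C)OC(C)=O)c1
F5 | step 5 | (3RS)-3-[(10R)-10-acetoxy-13-oxotetradecyl]-5,7-dimethoxy-2-benzofuran-1(3H)-one (1:1 C3-epimer mixture) | COc1cc(OC)c2c(c1)C(CCCCCCCCC[C@H](CCC(C)=O)OC(C)=O)OC2=O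
F6 | step 5 | (3R)-3-[(10R)-10-acetoxy-13-oxotetradecyl]-5,7-dimethoxy-2-benzofuran-1(3H)-one | COc1cc(OC)c2c(c1)[C@@H](CCCCCCCCC[C@H](CCC(C)=O)OC(C)=O)OC2=O
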